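A direct plan would assemble the permethylated chain with copper: Ullmann coupling of 5-iodo-1,2,3-trimethoxybenzene A1 with 2,6-dimethoxyphenol A2, chain extension with 4-bromo-2,6-dimethoxyphenol A3 by iridium C–H borylation and Chan–Lam aryloxylation in one flask, a second Ullmann coupling with 2,4,6-trimethoxyphenol A4 to the decamethyl ether A5, and BBr3 at the end.
Its weakest steps would be:
- the one-flask borylation/aryloxylation with A3: a crude pinacol boronate and a di-ortho-methoxy bromophenol under air and divalent copper have no precedent, and the electron-rich phenol would be oxidised faster than it is arylated;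
- the Ullmann etherifications: the nucleophile would each time be a phenoxide flanked by two methoxy groups (A2, A4), a poor partner for copper, and in the last coupling the halide would be an electron-rich bromide;
- the ten-fold demethylation of A5 with BBr3 as the last step: ten sites must react completely while an air-sensitive decaphenol sits in a strong Lewis acid.

**Retrosynthetic overview**
Ring A is the benzene-1,3,5-triol end, rings B and C are the inner rings, ring D is the 3,4,5-trihydroxyphenoxy end. Each ether oxygen is bound to a carbon between two C–OH carbons (C2 of ring A, C4 of rings B and C), and the carbon para to it carries the next oxygen.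
Every diaryl ether is cut on this flanked side: a para-formyl group makes the flanked carbon an SNAr acceptor (a 4-fluoro aldehyde monomer) and an unhindered phenoxide adds. Dakin oxidation then turns the formyl carbon into the para C–O bond, which is the phenol of the next cycle.
The rings are joined in the order D, C, B, A and none is built. One monomer serves as rings C, B and A, and it and the ring D phenol both come from 3,4,5-tris(benzyloxy)benzaldehyde.
The hindered partner is the electrophile, where the small fluoride leaves, and never the phenoxide. No copper and no boron relay are used; the nine benzyl ethers arrive with the starting material and leave by hydrogenolysis instead of BBr3.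

Key step: step 4

Assumption: 3,4,5-tris(benzyloxy)benzaldehyde (1) is taken as a commercial starting material; the target has no stereocentre.

Step 1
Reactants: 1 3,4,5-tris(benzyloxy)benzaldehyde
Product: 3 3,4,5-tris(benzyloxy)phenol, via aryl formate 2 (not isolated)
Conditions: 30% H2O2 (1.5 equiv), H2SO4 (10 mol %), MeOH–CH2Cl2, rt
Reagents that add atoms: hydrogen peroxide, OO
Why: Acid-catalysed Dakin oxidation (Baeyer–Villiger type), in which H2O2 adds to the formyl group and the electron-rich 3,4,5-trialkoxyphenyl group migrates to oxygen to give formate 2, which methanol cleaves in the same flask while the benzyl ethers stay inert.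

Step 2
Reactants: 1 3,4,5-tris(benzyloxy)benzaldehyde
Product: 4 3,5-bis(benzyloxy)-4-hydroxybenzaldehyde
Conditions: BCl3 (1.1 equiv), CH2Cl2, −78 °C to −40 °C; then H2O
Reagents that add atoms: none
Why: Regioselective Lewis acid-mediated ether cleavage at the central oxygen of a 3,4,5-trialkoxybenzaldehyde, in which the benzyloxy group at C4 is twisted out of the ring plane by its two neighbours and stands para to the formyl group, so that its oxygen is the most basic site for BCl3 (held as a chelate with a neighbouring oxygen) and its aryloxide the best leaving group when chloride takes the benzyl group; one equivalent of BCl3 at low temperature should spare the two outer ethers.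

Step 3
Reactants: 4 3,5-bis(benzyloxy)-4-hydroxybenzaldehyde
Product: 6 3,5-bis(benzyloxy)-4-fluorobenzaldehyde, via aryl fluorosulfonate 5 (not isolated)
Conditions: SO2F2 (1 atm), NMe4F (3 equiv, anhydrous), DMF, rt then 80 °C
Reagents that add atoms: tetramethylammonium fluoride, C[N+](C)(C)C.[F-]
Why: Deoxyfluorination of a phenol through its aryl fluorosulfonate, in which the phenoxide of 4 is sulfonylated by SO2F2 to 5 and fluoride then attacks the ring carbon that carries the fluorosulfonate, activated by the para-formyl group, in an SNAr-type substitution that expels fluorosulfonate.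

Step 4
Reactants: 3 3,4,5-tris(benzyloxy)phenol; 6 3,5-bis(benzyloxy)-4-fluorobenzaldehyde
Product: 9 3,5-bis(benzyloxy)-4-[3,4,5-tris(benzyloxy)phenoxy]phenol, via diaryl ether aldehyde 7 (not isolated), via aryl formate 8 (not isolated)
Conditions: K2CO3 (2.0 equiv), 6 (1.1 equiv), sulfolane, 140 °C, N2; filter from the potassium salts; then MeOH, H2SO4 (0.2 equiv), 30% H2O2 (1.5 equiv), rt
Reagents that add atoms: hydrogen peroxide, OO
Why: The potassium phenoxide of 3, which has two free ortho positions, adds to C4 of 6, the only carbon that bears a leaving group, to give a Meisenheimer anion delocalised into the para-formyl group, and loss of fluoride gives 7 (SNAr); in the second stage H2O2 adds to the protonated formyl group and the aryl group migrates from carbon to oxygen in the Criegee-type adduct to give formate 8, which methanol cleaves to 9. The closest known reaction types are the SNAr diaryl ether synthesis from 4-fluorobenzaldehydes and phenoxides in dipolar aprotic solvents and the acid-catalysed Dakin oxidation of 3,4,5-trialkoxybenzaldehydes. No ring is closed and no stereocentre is formed. The step needs single arylation, which is secured because 7 has no phenol until the oxidation stage; it needs attack at the flanked carbon, which is helped because the hindrance sits on the electrophile, where the small fluoride leaves, and not on the nucleophile; and it needs aryl rather than hydride migration, which the para-aryloxy group and the electron-rich ring secure. The new hydroxyl stands para to the new ether, exactly where ring C of the target carries its second linking oxygen, so 9 is the nucleophile of the next cycle.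

Step 5
Reactants: 9 3,5-bis(benzyloxy)-4-[3,4,5-tris(benzyloxy)phenoxy]phenol; 6 3,5-bis(benzyloxy)-4-fluorobenzaldehyde
Product: 12 3,5-bis(benzyloxy)-4-{3,5-bis(benzyloxy)-4-[3,4,5-tris(benzyloxy)phenoxy]phenoxy}phenol, via trimer aldehyde 10 (not isolated), via trimer formate 11 (not isolated)
Conditions: K2CO3 (2.0 equiv), 6 (1.1 equiv), sulfolane, 140 °C, N2; filter from the potassium salts; then MeOH–CH2Cl2, H2SO4 (0.2 equiv), 30% H2O2 (1.5 equiv), rt
Reagents that add atoms: hydrogen peroxide, OO
Why: Second cycle of SNAr etherification and Dakin oxidation, in which the phenoxide of 9 (again with free ortho positions) displaces fluoride from 6, only the formyl-bearing ring of 10 is activated for any exchange, and the formyl group is then converted into the phenol of ring B.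

Step 6
Reactants: 12 3,5-bis(benzyloxy)-4-{3,5-bis(benzyloxy)-4-[3,4,5-tris(benzyloxy)phenoxy]phenoxy}phenol; 6 3,5-bis(benzyloxy)-4-fluorobenzaldehyde
Product: 15 3,5-bis(benzyloxy)-4-{3,5-bis(benzyloxy)-4-{3,5-bis(benzyloxy)-4-[3,4,5-tris(benzyloxy)phenoxy]phenoxy}phenoxy}phenol, via tetramer aldehyde 13 (not isolated), via tetramer formate 14 (not isolated)
Conditions: K2CO3 (2.0 equiv), 6 (1.2 equiv), sulfolane, 140 °C, N2; filter from the potassium salts; then MeOH–CH2Cl2, H2SO4 (0.2 equiv), 30% H2O2 (1.5 equiv), rt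
Reagents that add atoms: hydrogen peroxide, OO
Why: Third cycle of SNAr etherification and Dakin oxidation, which attaches ring A through its flanked carbon and turns its formyl group into the free para-hydroxyl that the target carries at C5 of ring A.

Step 7
Reactants: 15 3,5-bis(benzyloxy)-4-{3,5-bis(benzyloxy)-4-{3,5-bis(benzyloxy)-4-[3,4,5-tris(benzyloxy)phenoxy]phenoxy}phenoxy}phenol
Product: 16 2-{4-[3,5-dihydroxy-4-(3,4,5-trihydroxyphenoxy)phenoxy]-3,5-dihydroxyphenoxy}benzene-1,3,5-triol (CNP0333502.0)
Conditions: H2 (1 atm), 10% Pd/C, THF–MeOH, rt; filtration under Ar; Sephadex LH-20 (degassed MeOH)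
Reagents that add atoms: none
Why: Heterogeneous catalytic hydrogenolysis of benzyl aryl ethers on palladium, which should cleave all nine O–CH2Ph bonds under neutral, reducing conditions that leave the three diaryl ether bonds untouched and protect the air-sensitive decaphenol.

**Compound list**
1 | 3,4,5-tris(benzyloxy)benzaldehyde | O=Cc1cc(OCc2ccccc2)c(OCc2ccccc2)c(OCc2ccccc2)c1 | starting material
2 | 3,4,5-tris(benzyloxy)phenyl formate | O=COc1cc(OCc2ccccc2)c(OCc2ccccc2)c(OCc2ccccc2)c1 | intermediate
3 | 3,4,5-tris(benzyloxy)phenol | Oc1cc(OCc2ccccc2)c(OCc2ccccc2)c(OCc2ccccc2)c1 | intermediate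
4 | 3,5-bis(benzyloxy)-4-hydroxybenzaldehyde | O=Cc1cc(OCc2ccccc2)c(O)c(OCc2ccccc2)c1 | intermediate
5 | 2,6-bis(benzyloxy)-4-formylphenyl fluorosulfonate | O=Cc1cc(OCc2ccccc2)c(OS(=O)(=O)F)c(OCc2ccccc2)c1 | intermediate
6 | 3,5-bis(benzyloxy)-4-fluorobenzaldehyde | O=Cc1cc(OCc2ccccc2)c(F)c(OCc2ccccc2)c1 | intermediate
7 | 3,5-bis(benzyloxy)-4-[3,4,5-tris(benzyloxy)phenoxy]benzaldehyde | O=Cc1cc(OCc2ccccc2)c(Oc2cc(OCc3ccccc3)c(OCc3ccccc3)c(OCc3ccccc3)c2)c(OCc2ccccc2)c1 | intermediate
8 | 3,5-bis(benzyloxy)-4-[3,4,5-tris(benzyloxy)phenoxy]phenyl formate | O=COc1cc(OCc2ccccc2)c(Oc2cc(OCc3ccccc3)c(OCc3ccccc3)c(OCc3ccccc3)c2)c(OCc2ccccc2)c1 | intermediate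
9 | 3,5-bis(benzyloxy)-4-[3,4,5-tris(benzyloxy)phenoxy]phenol | Oc1cc(OCc2ccccc2)c(Oc2cc(OCc3ccccc3)c(OCc3ccccc3)c(OCc3ccccc3)c2)c(OCc2ccccc2)c1 | intermediate
10 | 3,5-bis(benzyloxy)-4-{3,5-bis(benzyloxy)-4-[3,4,5-tris(benzyloxy)phenoxy]phenoxy}benzaldehyde | O=Cc1cc(OCc2ccccc2)c(Oc2cc(OCc3ccccc3)c(Oc3cc(OCc4ccccc4)c(OCc4ccccc4)c(OCc4ccccc4)c3)c(OCc3ccccc3)c2)c(OCc2ccccc2)c1 | intermediate
11 | 3,5-bis(benzyloxy)-4-{3,5-bis(benzyloxy)-4-[3,4,5-tris(benzyloxy)phenoxy]phenoxy}phenyl formate | O=COc1cc(OCc2ccccc2)c(Oc2cc(OCc3ccccc3)c(Oc3cc(OCc4ccccc4)c(OCc4ccccc4)c(OCc4ccccc4)c3)c(OCc3ccccc3)c2)c(OCc2ccccc2)c1 | intermediate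
12 | 3,5-bis(benzyloxy)-4-{3,5-bis(benzyloxy)-4-[3,4,5-tris(benzyloxy)phenoxy]phenoxy}phenol | Oc1cc(OCc2ccccc2)c(Oc2cc(OCc3ccccc3)c(Oc3cc(OCc4ccccc4)c(OCc4ccccc4)c(OCc4ccccc4)c3)c(OCc3ccccc3)c2)c(OCc2ccccc2)c1 | intermediate
13 | 3,5-bis(benzyloxy)-4-{3,5-bis(benzyloxy)-4-{3,5-bis(benzyloxy)-4-[3,4,5-tris(benzyloxy)phenoxy]phenoxy}phenoxy}benzaldehyde | O=Cc1cc(OCc2ccccc2)c(Oc2cc(OCc3ccccc3)c(Oc3cc(OCc4ccccc4)c(Oc4cc(OCc5ccccc5)c(OCc5ccccc5)c(OCc5ccccc5)c4)c(OCc4ccccc4)c3)c(OCc3ccccc3)c2)c(OCc2ccccc2)c1 | intermediate
14 | 3,5-bis(benzyloxy)-4-{3,5-bis(benzyloxy)-4-{3,5-bis(benzyloxy)-4-[3,4,5-tris(benzyloxy)phenoxy]phenoxy}phenoxy}phenyl formate | O=COc1cc(OCc2ccccc2)c(Oc2cc(OCc3ccccc3)c(Oc3cc(OCc4ccccc4)c(Oc4cc(OCc5ccccc5)c(OCc5ccccc5)c(OCc5ccccc5)c4)c(OCc4ccccc4)c3)c(OCc3ccccc3)c2)c(OCc2ccccc2)c1 | intermediate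
15 | 3,5-bis(benzyloxy)-4-{3,5-bis(benzyloxy)-4-{3,5-bis(benzyloxy)-4-[3,4,5-tris(benzyloxy)phenoxy]phenoxy}phenoxy}phenol | Oc1cc(OCc2ccccc2)c(Oc2cc(OCc3ccccc3)c(Oc3cc(OCc4ccccc4)c(Oc4cc(OCc5ccccc5)c(OCc5ccccc5)c(OCc5ccccc5)c4)c(OCc4ccccc4)c3)c(OCc3ccccc3)c2)c(OCc2ccccc2)c1 | intermediate
16 | 2-{4-[3,5-dihydroxy-4-(3,4,5-trihydroxyphenoxy)phenoxy]-3,5-dihydroxyphenoxy}benzene-1,3,5-triol | Oc1cc(O)c(Oc2cc(O)c(Oc3cc(O)c(Oc4cc(O)c(O)c(O)c4)c(O)c3)c(O)c2)c(O)c1 | target

Total step count: 7. Longest linear sequence: 6 (steps 2, 3, 4, 5, 6, 7).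

Steps most likely to fail:

Step 4 (and its repeats, steps 5 and 6). The addition of the phenoxide to the fluorine-bearing carbon of 6 may be slow, because that carbon is shielded by two benzyloxy groups and activated only by the para-formyl group. At 140 °C transfer of benzyl groups to the phenoxide and base-induced disproportionation of the aldehyde would then compete. The fallback would make the same bond by palladium catalysis. It sets out from 4, which with Tf2O and pyridine in CH2Cl2 would give 2,6-bis(benzyloxy)-4-formylphenyl trifluoromethanesulfonate F1. C–O coupling of F1 with phenol 3 (Pd(OAc)2, tBuXPhos, K3PO4, toluene, 100 °C) would give aldehyde 7, where the route is rejoined for the Dakin stage.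

Step 3. Fluoride may attack the sulfur of fluorosulfonate 5 and return phenol 4 instead of attacking the shielded ring carbon. The fallback sets out from 4: perfluorobutanesulfonyl fluoride and Et3N would give 2,6-bis(benzyloxy)-4-formylphenyl nonafluorobutane-1-sulfonate F2. Palladium-catalysed nucleophilic fluorination of F2 (CsF, [(cinnamyl)PdCl]2, tBuBrettPhos, toluene, 110 °C) would then form the C–F bond by reductive elimination and return fluoride 6.

Step 2. A second benzyl group may be lost, or cleavage may occur at an outer oxygen, if boron does not discriminate enough between the three ethers. The fallback sets out from 1 and differentiates the oxygens by acidity instead. Hydrogenolysis (H2, Pd/C) would give 3,4,5-trihydroxybenzaldehyde F3. Allyl bromide (1.0 equiv) with NaHCO3 in DMF would alkylate its most acidic hydroxyl, the one para to the formyl group, to 4-(allyloxy)-3,5-dihydroxybenzaldehyde F4. BnBr and K2CO3 would give 4-(allyloxy)-3,5-bis(benzyloxy)benzaldehyde F5, and Pd(PPh3)4 with morpholine would remove the allyl group and return 4.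

Further compounds
F1 | step 4 | 2,6-bis(benzyloxy)-4-formylphenyl trifluoromethanesulfonate | O=Cc1cc(OCc2ccccc2)c(OS(=O)(=O)C(F)(F)F)c(OCc2ccccc2)c1
F2 | step 3 | 2,6-bis(benzyloxy)-4-formylphenyl nonafluorobutane-1-sulfonate | O=Cc1cc(OCc2ccccc2)c(OS(=O)(=O)C(F)(F)C(F)(F)C(F)(F)C(F)(F)F)c(OCc2ccccc2)c1
F3 | step 2 | 3,4,5-trihydroxybenzaldehyde | O=Cc1cc(O)c(O)c(O)c1
F4 | step 2 | 4-(allyloxy)-3,5-dihydroxybenzaldehyde | O=Cc1cc(O)c(OCC=C)c(O)c1
F5 | step 2 | 4-(allyloxy)-3,5-bis(benzyloxy)benzaldehyde | O=Cc1cc(OCc2ccccc2)c(OCC=C)c(OCc2ccccc2)c1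
A1 | direct plan | 5-iodo-1,2,3-trimethoxybenzene | COc1cc(I)cc(OC)c1OC
A2 | direct plan | 2,6-dimethoxyphenol | COc1cccc(OC)c1O
A3 | direct plan | 4-bromo-2,6-dimethoxyphenol | COc1cc(Br)cc(OC)c1O
A4 | direct plan | 2,4,6-trimethoxyphenol | COc1cc(OC)c(O)c(OC)c1
A5 | direct plan | 2-{4-[3,5-dimethoxy-4-(3,4,5-trimethoxyphenoxy)phenoxy]-3,5-dimethoxyphenoxy}-1,3,5-trimethoxybenzene | COc1cc(OC)c(Oc2cc(OC)c(Oc3cc(OC)c(Oc4cc(OC)c(OC)c(OC)c4)c(OC)c3)c(OC)c2)c(OC)c1
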